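**Plan** (atom labels C1–C25 and O6, O14, O16, O21, O25 follow the atom order of the target SMILES; the macrocycle is C2‑C3‑C4‑C5‑C7‑C9‑C10‑C11‑C12‑C13‑C19‑C22‑C23‑C24)
- Cuts, last-formed first: lactone bond O14–C13 and both trisubstituted oxiranes (C5–O6–C7, C13–O–C19), giving an E,E‑diene acid; the C24‑OH/C1=C2 unit, giving a C24–C2 oxirane that carries C1 as CH2O; ring bond C7–C9; chain bonds C2=C24, C22–C23 and C13=C19; C11/C17 from a δ‑lactone.
- Forward: vinyl/methyl δ‑lactone (C9–C13, C15, C17, C18) → ester aldehyde → two formyl‑ylide Wittig olefinations (C13=C19, then C24=C2) around a C22–C23 alkylation → oxirane → 14‑membered ring → exo‑methylene carbinol → two oxiranes and the six‑membered lactone in the last step.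
- Enabling feature: the E‑C5=C7 alkene carries methyl C8 on C7, the ring atom bonded to C9. A C7 alkenyl iodide of fixed geometry and a primary C9 borane from the only monosubstituted alkene (C9=C10) can therefore close the 14‑membered carbocycle, while C24‑OH and C1=C2 stay hidden in the C24–C2 oxirane.
- Stereochemistry: C11 from Rh/BINAP conjugate vinylation; C17 from trans alkylation of the lactone enolate; C24 from Sharpless epoxidation; C5, C7, C13, C19 from Shi epoxidation, with inversion at C13 on lactonisation; alkene geometry from stabilised ylides and syn‑hydrozirconation.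

Key step: step 17

Remark 1: (R)‑BINAP is assigned to the (R)‑lactone 3 by analogy with the facial preference of aryl additions to this lactone; the ligand antipode is taken if the sign of rotation of 3 disagrees.
Remark 2: the CIP label of C11 is S in 5–27 and R in 28–35 only because C10 loses its alkene duplicate atoms on hydroboration; the centre itself is never touched.

Step 1
Reactants: 1 5,6-dihydro-2H-pyran-2-one; 2 potassium vinyltrifluoroborate
Product: 3 (4R)-4-ethenyloxan-2-one
Conditions: [Rh(cod)2]BF4 (3 mol %), (R)-BINAP (3.3 mol %), toluene/H2O, 100 °C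
Reagents that add atoms: none
Why: Rhodium-catalysed asymmetric 1,4-addition (Hayashi–Miyaura type) in which the BINAP-bound vinylrhodium adds to one face of the cyclic enoate and water protonates the rhodium enolate, setting C11.

Step 2
Reactants: 3 (4R)-4-ethenyloxan-2-one
Product: 5 (3S,4S)-4-ethenyl-3-methyloxan-2-one, via lithium enolate 4 (not isolated)
Conditions: LiN(iPr)2 (1.05 equiv), THF, −78 °C; MeI, −78 → −40 °C
Reagents that add atoms: iodomethane, CI
Why: Kinetic lactone enolate alkylation in which the electrophile enters anti to the C4 vinyl group, giving the trans-3,4 lactone and so setting C17 relative to C11.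

Step 3
Reactants: 5 (3S,4S)-4-ethenyl-3-methyloxan-2-one
Product: 6 methyl (2S,3S)-3-(2-hydroxyethyl)-2-methylpent-4-enoate
Conditions: MeOH (solvent), camphorsulfonic acid (cat.), rt; Et3N, then concentrate cold
Reagents that add atoms: methanol, CO
Why: Acid-catalysed transesterification in methanol opens the δ-lactone without touching the α-stereocentre, and neutralisation before concentration keeps the hydroxy ester from closing again (recovered 5 is recycled).

Step 4
Reactants: 6 methyl (2S,3S)-3-(2-hydroxyethyl)-2-methylpent-4-enoate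
Product: 7 methyl (2S,3S)-2-methyl-3-(2-oxoethyl)pent-4-enoate
Conditions: Dess–Martin periodinane, NaHCO3, CH2Cl2, 0 °C → rt
Reagents that add atoms: none
Why: Buffered Dess–Martin oxidation of the primary alcohol gives an aldehyde that has no α-stereocentre to lose.

Step 5
Reactants: 7 methyl (2S,3S)-2-methyl-3-(2-oxoethyl)pent-4-enoate; 8 2-(triphenylphosphoranylidene)propanal
Product: 9 methyl (2S,3S,5E)-3-ethenyl-2,6-dimethyl-7-oxohept-5-enoate
Conditions: toluene, 90 °C
Reagents that add atoms: none
Why: Wittig olefination with a formyl-stabilised ylide should give the E-2-methyl enal (E-C13=C19) under thermodynamic control, the product enal being too unreactive to add a second ylide.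

Step 6
Reactants: 9 methyl (2S,3S,5E)-3-ethenyl-2,6-dimethyl-7-oxohept-5-enoate
Product: 10 methyl (2S,3S,5E)-3-ethenyl-7-hydroxy-2,6-dimethylhept-5-enoate
Conditions: NaBH4, CeCl3·7H2O, MeOH, −20 °C
Reagents that add atoms: none
Why: Luche reduction reduces the enal carbonyl 1,2 and leaves the methyl ester and the alkenes untouched.

Step 7
Reactants: 10 methyl (2S,3S,5E)-3-ethenyl-7-hydroxy-2,6-dimethylhept-5-enoate
Product: 11 methyl (2S,3S,5E)-7-bromo-3-ethenyl-2,6-dimethylhept-5-enoate
Conditions: CBr4, PPh3, 2,6-lutidine, CH2Cl2, −20 → 0 °C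
Reagents that add atoms: tetrabromomethane, BrC(Br)(Br)Br
Why: Appel bromination displaces the activated primary allylic oxygen at C22 by SN2 at low temperature, so the alkene should neither migrate nor isomerise.

Step 8
Reactants: 11 methyl (2S,3S,5E)-7-bromo-3-ethenyl-2,6-dimethylhept-5-enoate; 12 acetaldehyde N,N-dimethylhydrazone
Product: 15 methyl (2S,3S,5E)-3-ethenyl-2,6-dimethyl-9-oxonon-5-enoate, via lithiated hydrazone 13 (not isolated), via alkylated hydrazone 14 (not isolated)
Conditions: 12, LiN(iPr)2 (1.0 equiv), THF, 0 °C; 11, −78 → −40 °C; then sat. aq. oxalic acid, Et2O, rt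
Reagents that add atoms: water, O
Why: Corey–Enders-type alkylation in which the azaenolate (an acetaldehyde enolate equivalent) displaces the reactive allylic bromide by SN2 at C22 faster than it deprotonates or attacks the hindered ester at −78 °C, and mild biphasic acid then releases the aldehyde, forming C22–C23.

Step 9
Reactants: 16 hex-4-yn-1-ol
Product: 18 (4E)-5-iodohex-4-en-1-ol, via alkenylzirconocene chloride 17 (not isolated)
Conditions: Cp2Zr(H)Cl (2.5 equiv), THF, rt → 45 °C; I2, 0 °C
Reagents that add atoms: iodine, II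
Why: syn-Hydrozirconation of the internal alkyne with excess Cp2Zr(H)Cl equilibrates zirconium onto the less hindered methyl-bearing carbon and iodinolysis proceeds with retention, giving the E-iodoalkene that becomes C5=C7–I.

Step 10
Reactants: 18 (4E)-5-iodohex-4-en-1-ol
Product: 19 (2E)-2,6-diiodohex-2-ene
Conditions: I2, PPh3, imidazole, CH2Cl2, 0 °C
Reagents that add atoms: iodine, II
Why: Appel-type iodination proceeds by SN2 on the primary alkoxyphosphonium ion and cannot touch the alkenyl iodide.

Step 11
Reactants: 19 (2E)-2,6-diiodohex-2-ene; 20 triphenylphosphine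
Product: 21 [(4E)-5-iodohex-4-en-1-yl]triphenylphosphonium iodide
Conditions: MeCN, 80 °C
Reagents that add atoms: none
Why: SN2 quaternisation of the phosphine occurs only at the primary alkyl iodide, the alkenyl iodide being inert to substitution.

Step 12
Reactants: 21 [(4E)-5-iodohex-4-en-1-yl]triphenylphosphonium iodide
Product: 23 (5E)-6-iodo-2-(triphenylphosphoranylidene)hept-5-enal, via phosphorus ylide 22 (not isolated)
Conditions: NaN(SiMe3)2 (1 equiv), THF, −78 → 0 °C; HCO2Et, −78 °C; NaN(SiMe3)2 (1 equiv), −78 °C → rt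
Reagents that add atoms: ethyl formate, CCOC=O
Why: C-Formylation of the non-stabilised ylide by the formate ester followed by deprotonation of the acylphosphonium ion gives the stabilised α-formyl ylide, the second equivalent of base preventing loss of ylide by transylidation.

Step 13
Reactants: 15 methyl (2S,3S,5E)-3-ethenyl-2,6-dimethyl-9-oxonon-5-enoate; 23 (5E)-6-iodo-2-(triphenylphosphoranylidene)hept-5-enal
Product: 24 methyl (2S,3S,5E,9E,13E)-3-ethenyl-10-formyl-14-iodo-2,6-dimethylpentadeca-5,9,13-trienoate
Conditions: toluene, 100 °C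
Reagents that add atoms: none
Why: Wittig olefination with the α-alkyl-α-formyl ylide should give the E-trisubstituted enal (CHO trans to C23), forming C24=C2 and leaving C1 as the handle for the next steps.

Step 14
Reactants: 24 methyl (2S,3S,5E,9E,13E)-3-ethenyl-10-formyl-14-iodo-2,6-dimethylpentadeca-5,9,13-trienoate
Product: 25 methyl (2S,3S,5E,9E,13E)-3-ethenyl-10-(hydroxymethyl)-14-iodo-2,6-dimethylpentadeca-5,9,13-trienoate
Conditions: NaBH4, CeCl3·7H2O, MeOH, −20 °C
Reagents that add atoms: none
Why: Luche reduction converts the enal into the allylic alcohol without reducing the methyl ester, so no ester differentiation is needed.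

Step 15
Reactants: 25 methyl (2S,3S,5E,9E,13E)-3-ethenyl-10-(hydroxymethyl)-14-iodo-2,6-dimethylpentadeca-5,9,13-trienoate
Product: 26 seco epoxy alcohol with (2R,24R) C24–C2 oxirane and C1H2OH on C2
Conditions: Ti(OiPr)4 (10 mol %), D-(−)-diisopropyl tartrate (12 mol %), t-BuOOH, 4 Å MS, CH2Cl2, −20 °C
Reagents that add atoms: tert-butyl hydroperoxide, CC(C)(C)OO
Why: Sharpless asymmetric epoxidation acts only on the allylic alcohol among the four alkenes, and with the D-(−)-tartrate the E-2,3-disubstituted allylic alcohol is epoxidised on the face that gives 24R (and 2R), the C24–O bond that survives into the target.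

Step 16
Reactants: 26 seco epoxy alcohol
Product: 27 seco silyl ether (C1H2OTBS on the C24–C2 oxirane; C7 iodide; C9=C10 vinyl)
Conditions: TBSCl, imidazole, CH2Cl2, 0 °C → rt
Reagents that add atoms: tert-butyldimethylsilyl chloride, CC(C)(C)[Si](C)(C)Cl
Why: Silylation masks the only hydroxyl group so that neither the borane nor the aqueous base of the next step meets a free epoxy alcohol.

Step 17
Reactants: 27 seco silyl ether
Product: 29 macrocyclic silyl-oxirane ester (14-membered ring; E-C5=C7 and E-C13=C19), via B-alkyl-9-BBN borane 28 (not isolated)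
Conditions: 9-BBN (1.5 equiv), THF, rt; H2O; then slow addition to PdCl2(dppf) (15 mol %), AsPh3 (30 mol %), Cs2CO3 (3 equiv), DMF/THF/H2O, 50 °C, ca. 2 mM
Reagents that add atoms: none
Why: 9-BBN adds anti-Markovnikov to the only monosubstituted alkene (C9=C10) to give the primary C9 borane; base converts it into the borate, the C7–I bond adds oxidatively to zerovalent palladium with retention of the E geometry, and transmetalation of the primary alkyl group followed by reductive elimination from divalent palladium forms C7–C9. The closest known reaction type is the B-alkyl Suzuki–Miyaura macrocyclisation. The 14-membered carbocycle closes by intramolecular sp2–sp3 coupling through a macrocyclic alkyl(alkenyl)palladium intermediate under slow addition and high dilution. No stereocentre is formed; C2, C11, C17 and C24 are spectators. The step needs site-selective hydroboration, which is secured because the trisubstituted C13=C19 alkene and the iodoalkene are inert to 9-BBN at rt and the exo-methylene is absent, being stored as the C24–C2 oxirane with C1 as a silyl ether. It also needs retention of the iodide geometry, which is inherent to the mechanism, and ring closure over oligomerisation, which dilution and the AsPh3-accelerated transmetalation should favour.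

Step 18
Reactants: 29 macrocyclic silyl-oxirane ester
Product: 30 macrocyclic epoxy alcohol (C1H2OH on C2)
Conditions: Bu4NF, AcOH, THF, 0 °C → rt
Reagents that add atoms: none
Why: Fluoride cleaves the primary silyl ether, and the acetic acid buffer suppresses Payne rearrangement of the liberated epoxy alkoxide.

Step 19
Reactants: 30 macrocyclic epoxy alcohol
Product: 31 macrocyclic epoxy iodide (C1H2I on C2)
Conditions: I2, PPh3, imidazole, CH2Cl2, 0 °C, dark
Reagents that add atoms: iodine, II
Why: Appel-type iodination of the primary alcohol of a 2,3-epoxy alcohol, the phosphonium reagent being consumed by the alcohol at 0 °C before it can open the trisubstituted oxirane.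

Step 20
Reactants: 31 macrocyclic epoxy iodide
Product: 32 macrocyclic triene hydroxy ester (C1=C2 exo-methylene; 24R alcohol)
Conditions: Zn dust, AcOH, EtOH, rt
Reagents that add atoms: none
Why: Zinc inserts into the C1–I bond and the organozinc undergoes β-elimination with cleavage of the oxirane C2–O bond, a reductive opening that can only give C1=C2 and the C24 alcohol with its C–O bond and 24R configuration intact, under conditions too weakly basic to enolise the ester.

Step 21
Reactants: 32 macrocyclic triene hydroxy ester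
Product: 33 macrocyclic triene hydroxy acid
Conditions: LiOH·H2O, THF/MeOH/H2O, rt; aq. HCl to pH 4
Reagents that add atoms: lithium hydroxide, [Li+].[OH-]
Why: Saponification of the methyl ester at room temperature, the carboxylate once formed resisting α-deprotonation so that C17 should be kept.

Step 22
Reactants: 33 macrocyclic triene hydroxy acid
Product: 35 target hydroxy lactone bis-oxirane, via bis-epoxy acid 34 (not isolated)
Conditions: L-fructose-derived Shi ketone (0.6 equiv), KHSO5 (as 2KHSO5·KHSO4·K2SO4), K2CO3, Bu4NHSO4, MeCN/CH2(OMe)2, aq. Na2B4O7 buffer (pH 10.5), 0 °C; aq. NaH2PO4 to pH 5; PPTS (cat.), CH2Cl2, rt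
Reagents that add atoms: potassium peroxymonosulfate, [K+].[O-]S(=O)(=O)OO
Why: Shi epoxidation in which the chiral dioxirane attacks both electron-rich E-trisubstituted alkenes through the spiro transition state on the face giving the (5S,7S) and (13S,19S) oxiranes, faster than the less electron-rich 1,1-disubstituted alkene; the carboxylic acid then opens the C13–C19 oxirane at C13 by 6-exo attack with inversion (13S → 13R), giving the δ-lactone and the C19 tertiary alcohol.

**Compound list**
1 | 5,6-dihydro-2H-pyran-2-one | O=C1C=CCCO1 | starting material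
2 | potassium vinyltrifluoroborate | C=C[B-](F)(F)F.[K+] | starting material
3 | (4R)-4-ethenyloxan-2-one | C=C[C@@H]1CCOC(=O)C1 | intermediate
4 | lithium enolate of 3 (formed in the flask) | C=C[C@@H]1CCOC(O[Li])=C1 | intermediate
5 | (3S,4S)-4-ethenyl-3-methyloxan-2-one (methyl and vinyl trans) | C[C@@H]1C(=O)OCC[C@H]1C=C | intermediate
6 | methyl (2S,3S)-3-(2-hydroxyethyl)-2-methylpent-4-enoate | C=C[C@@H]([C@H](C)C(=O)OC)CCO | intermediate
7 | methyl (2S,3S)-2-methyl-3-(2-oxoethyl)pent-4-enoate | C=C[C@@H]([C@H](C)C(=O)OC)CC=O | intermediate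
8 | 2-(triphenylphosphoranylidene)propanal | CC(C=O)=P(c1ccccc1)(c1ccccc1)c1ccccc1 | starting material
9 | methyl (2S,3S,5E)-3-ethenyl-2,6-dimethyl-7-oxohept-5-enoate | C=C[C@@H]([C@H](C)C(=O)OC)C/C=C(\C)C=O | intermediate
10 | methyl (2S,3S,5E)-3-ethenyl-7-hydroxy-2,6-dimethylhept-5-enoate | C=C[C@@H]([C@H](C)C(=O)OC)C/C=C(\C)CO | intermediate
11 | methyl (2S,3S,5E)-7-bromo-3-ethenyl-2,6-dimethylhept-5-enoate | C=C[C@@H]([C@H](C)C(=O)OC)C/C=C(\C)CBr | intermediate
12 | acetaldehyde N,N-dimethylhydrazone | CC=NN(C)C | starting material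
13 | lithiated acetaldehyde N,N-dimethylhydrazone (formed in the flask) | [Li]CC=NN(C)C | intermediate
14 | N,N-dimethylhydrazone of 15 (formed in the flask) | C=C[C@@H]([C@H](C)C(=O)OC)C/C=C(\C)CCC=NN(C)C | intermediate
15 | methyl (2S,3S,5E)-3-ethenyl-2,6-dimethyl-9-oxonon-5-enoate | C=C[C@@H]([C@H](C)C(=O)OC)C/C=C(\C)CCC=O | intermediate
16 | hex-4-yn-1-ol | CC#CCCCO | starting material
17 | (E)-alkenylzirconocene chloride from 16, zirconium on the methyl-bearing carbon, oxygen bound as zirconium alkoxide (formed in the flask) | C/C(=C\CCCO[Zr](Cl)(C1C=CC=C1)C1C=CC=C1)[Zr](Cl)(C1C=CC=C1)C1C=CC=C1 | intermediate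
18 | (4E)-5-iodohex-4-en-1-ol | C/C(I)=C\CCCO | intermediate
19 | (2E)-2,6-diiodohex-2-ene | C/C(I)=C\CCCI | intermediate
20 | triphenylphosphine | c1ccc(cc1)P(c1ccccc1)c1ccccc1 | starting material
21 | [(4E)-5-iodohex-4-en-1-yl]triphenylphosphonium iodide | C/C(I)=C\CCC[P+](c1ccccc1)(c1ccccc1)c1ccccc1.[I-] | intermediate
22 | [(4E)-5-iodohex-4-en-1-ylidene]triphenylphosphorane (formed in the flask) | C/C(I)=C\CCC=P(c1ccccc1)(c1ccccc1)c1ccccc1 | intermediate
23 | (5E)-6-iodo-2-(triphenylphosphoranylidene)hept-5-enal | C/C(I)=C\CCC(C=O)=P(c1ccccc1)(c1ccccc1)c1ccccc1 | intermediate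
24 | methyl (2S,3S,5E,9E,13E)-3-ethenyl-10-formyl-14-iodo-2,6-dimethylpentadeca-5,9,13-trienoate | C=C[C@@H]([C@H](C)C(=O)OC)C/C=C(\C)CC/C=C(/C=O)CC/C=C(\C)I | intermediate
25 | methyl (2S,3S,5E,9E,13E)-3-ethenyl-10-(hydroxymethyl)-14-iodo-2,6-dimethylpentadeca-5,9,13-trienoate | C=C[C@@H]([C@H](C)C(=O)OC)C/C=C(\C)CC/C=C(/CO)CC/C=C(\C)I | intermediate
26 | methyl (2S,3S,5E)-3-ethenyl-8-[(2R,3R)-3-(hydroxymethyl)-3-[(3E)-4-iodopent-3-en-1-yl]oxiran-2-yl]-2,6-dimethyloct-5-enoate | C=C[C@@H]([C@H](C)C(=O)OC)C/C=C(\C)CC[C@H]1O[C@@]1(CO)CC/C=C(\C)I | intermediate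
27 | tert-butyldimethylsilyl ether of 26 at the oxirane CH2OH; descriptors as in 26 | C=C[C@@H]([C@H](C)C(=O)OC)C/C=C(\C)CC[C@H]1O[C@@]1(CO[Si](C)(C)C(C)(C)C)CC/C=C(\C)I | intermediate
28 | B-alkyl-9-BBN borane: 27 with C9H2–C10H2 in place of the vinyl group and 9-borabicyclo[3.3.1]nonan-9-yl on C9; (2R,11R,17S,24R) (formed in the flask) | B1(CC[C@@H]([C@H](C)C(=O)OC)C/C=C(\C)CC[C@H]3O[C@@]3(CO[Si](C)(C)C(C)(C)C)CC/C=C(\C)I)C2CCCC1CCC2 | intermediate
29 | 14-membered carbocycle with E-C5=C7 (methyl C8 on C7) and E-C13=C19 (methyl C20 on C19), ring-fused (2R,24R) C24–C2 oxirane bearing CH2OTBS on C2, and (11R) C11 carrying the (17S)-CH(CH3)CO2Me group | C/C1=C\CC[C@]2(CO[Si](C)(C)C(C)(C)C)O[C@@H]2CC/C(C)=C/C[C@H]([C@H](C)C(=O)OC)CC1 | intermediate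
30 | desilylated 29: CH2OH on C2 of the oxirane; (2R,11R,17S,24R) | C/C1=C\CC[C@]2(CO)O[C@@H]2CC/C(C)=C/C[C@H]([C@H](C)C(=O)OC)CC1 | intermediate
31 | iodide of 30: CH2I on C2 of the oxirane; (2S,11R,17S,24R), the C2 label changing by priority only | C/C1=C\CC[C@]2(CI)O[C@@H]2CC/C(C)=C/C[C@H]([C@H](C)C(=O)OC)CC1 | intermediate
32 | 14-membered triene: C1=C2 exo-methylene, (24R)-OH, E-C5=C7, E-C13=C19, (11R) C11 carrying the (17S)-CH(CH3)CO2Me group | C=C1CC/C=C(\C)CC[C@@H]([C@H](C)C(=O)OC)C/C=C(\C)CC[C@H]1O | intermediate
33 | carboxylic acid of 32 | C=C1CC/C=C(\C)CC[C@@H]([C@H](C)C(=O)O)C/C=C(\C)CC[C@H]1O | intermediate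
34 | (5S,7S,13S,19S)-bis-oxirane of 33; (11R,17S,24R) (formed in the flask) | C=C1CC[C@@H]2O[C@@]2(C)CC[C@@H]([C@H](C)C(=O)O)C[C@@H]2O[C@@]2(C)CC[C@H]1O | intermediate
35 | target: (5S,7S,11R,13R,17S,19S,24R); 14-membered carbocycle with C5–O6–C7 oxirane (methyl C8 on C7), δ-lactone C13–O14–C15(=O)–C17–C11–C12 (methyl C18 on C17), tertiary alcohol and methyl C20 on C19, secondary alcohol on C24 and C1=C2 exo-methylene | C=C1CC[C@@H]2O[C@@]2(C)CC[C@@H]2C[C@@H](OC(=O)[C@H]2C)[C@@](C)(O)CC[C@H]1O | target

**Count:** 22 steps in total. The longest linear sequence is 18 steps (steps 1–8, then 13–22, from 5,6-dihydro-2H-pyran-2-one); the ylide branch (steps 9–12) has 4 steps.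

**Steps most likely to fail**

Step 17. Intermolecular coupling to oligomers, protodeboronation of the borane, or slow oxidative addition at the hindered 2-iodo-2-alkene may outrun ring closure. The fallback sets out from 27 and forms the same bond through an organozinc, without aqueous base. The borane 28 would be oxidised (NaBO3·4H2O) to the primary C9 alcohol F1 and converted (I2, PPh3, imidazole) into the primary C9 iodide F2. Zinc (Zn dust, LiCl, THF) would insert into the alkyl C–I bond only, giving the alkylzinc iodide F3. An intramolecular Negishi coupling (Pd2(dba)3 as the zerovalent palladium source, tri(2-furyl)phosphine, THF/NMP, high dilution) would then close F3 onto the C7 iodide and return to the route at 29.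

Step 22. The dioxirane may also attack the exo-methylene, the ring conformation may override the catalyst at one alkene, or acid may open the C5–C7 oxirane transannularly during lactonisation. The fallback sets out from 29 and epoxidises while the exo-methylene is still masked. Saponification (LiOH) would give the silyl-oxirane acid F4. The same ketone/KHSO5 system would give the bis-epoxy acid F5 and, after mild acid, the silyl-protected hydroxy lactone F6. Buffered fluoride would free the epoxy alcohol F7, and MsCl/Et3N would give the mesylate F8. NaI and Zn in butanone would pass through the epoxy iodide F9 and open the C24–C2 oxirane reductively, rejoining the route at 35.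

Step 8. Proton transfer from C17 to the azaenolate (epimerisation), addition to the ester, or SN2′ attack may compete with alkylation. The fallback sets out from 11 and avoids a strongly basic enolate equivalent. Copper-catalysed coupling (Li2CuCl4 cat., THF, −40 °C) with commercial (1,3-dioxolan-2-ylmethyl)magnesium bromide would give the dioxolane acetal F10. Its hydrolysis (PPTS, acetone/H2O) returns to the route at 15.

Further compounds
F1 | step 17 | primary C9 alcohol from hydroboration–oxidation of 27 | OCC[C@@H]([C@H](C)C(=O)OC)C/C=C(\C)CC[C@H]1O[C@@]1(CO[Si](C)(C)C(C)(C)C)CC/C=C(\C)I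
F2 | step 17 | primary C9 iodide | ICC[C@@H]([C@H](C)C(=O)OC)C/C=C(\C)CC[C@H]1O[C@@]1(CO[Si](C)(C)C(C)(C)C)CC/C=C(\C)I
F3 | step 17 | alkylzinc iodide at C9 | I[Zn]CC[C@@H]([C@H](C)C(=O)OC)C/C=C(\C)CC[C@H]1O[C@@]1(CO[Si](C)(C)C(C)(C)C)CC/C=C(\C)I
F4 | step 22 | silyl-oxirane acid (carboxylic acid of 29) | C/C1=C\CC[C@]2(CO[Si](C)(C)C(C)(C)C)O[C@@H]2CC/C(C)=C/C[C@H]([C@H](C)C(=O)O)CC1
F5 | step 22 | bis-epoxy acid with the silyl-oxirane intact | C(O[Si](C)(C)C(C)(C)C)[C@]12CC[C@@H]3O[C@@]3(C)CC[C@@H]([C@H](C)C(=O)O)C[C@@H]3O[C@@]3(C)CC[C@H]1O2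
F6 | step 22 | silyl-protected hydroxy lactone with C5–C7 and C24–C2 oxiranes | C(O[Si](C)(C)C(C)(C)C)[C@]12CC[C@@H]3O[C@@]3(C)CC[C@@H]3C[C@@H](OC(=O)[C@H]3C)[C@@](C)(O)CC[C@H]1O2
F7 | step 22 | epoxy alcohol (CH2OH on C2) of the hydroxy lactone | OC[C@]12CC[C@@H]3O[C@@]3(C)CC[C@@H]3C[C@@H](OC(=O)[C@H]3C)[C@@](C)(O)CC[C@H]1O2
F8 | step 22 | mesylate of F7 | CS(=O)(=O)OC[C@]12CC[C@@H]3O[C@@]3(C)CC[C@@H]3C[C@@H](OC(=O)[C@H]3C)[C@@](C)(O)CC[C@H]1O2
F9 | step 22 | epoxy iodide (CH2I on C2) of the hydroxy lactone | IC[C@]12CC[C@@H]3O[C@@]3(C)CC[C@@H]3C[C@@H](OC(=O)[C@H]3C)[C@@](C)(O)CC[C@H]1O2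
F10 | step 8 | dioxolane acetal of 15 | C=C[C@@H]([C@H](C)C(=O)OC)C/C=C(\C)CCC1OCCO1
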